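**Plan**

- Numbering: decalin C1–C10 with C11 as the CH2 link (terpenoid numbering); quinone C1′(=O), C2′(OH), C3′(bears C11), C4′(=O), C5′(OMe), C6′(H).
- Retrosynthetic cuts, in order: C2′–OH back to C2′–OMe; quinone to hydroquinone; ring bond C4′–C5′ opened and C1′–C4′ re-closed (hydroquinone to 4-hydroxy-4-vinylcyclobutenone); C1′–C6′ (vinyllithium); C3′–C11 (alkyllithium plus dimethyl squarate); C7–C8 and C9–C10 (Diels–Alder).
- Forward: ring A is bought, ring B closes by Diels–Alder, the olefin is moved to C5=C10, C11 is lithiated and joined to the squarate, the methoxyvinyl unit is added, and the quinone ring is made last by ring expansion.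
- Enabling feature: the quinone ring has oxygen on C1′, C2′, C4′ and C5′, its only carbon substituent (C11) on C3′ and H on C6′. This is a squarate C4 unit (C1′–C4′) plus a methoxyvinyl C2 unit (C5′, C6′), with the regiochemistry fixed by the order of the two additions.
- Stereochemistry: C8 (S) and C9 (R) both come from one catalytic asymmetric Diels–Alder reaction (cis-methyls from the E-enal, absolute sense from the catalyst); C10 is formed and then erased.

Key step: step 10

Remark: "decalinylmethyl" in the names stands for [(1R,2S)-1,2,5,5-tetramethyl-1,2,3,4,5,6,7,8-octahydronaphthalen-1-yl]methyl (C9 = ring C1, C8 = ring C2).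
Remark: C10 of the Diels–Alder adduct (C8a in the names) is expected as an endo/exo mixture and is left undefined in 7–9; it becomes sp2 in step 6.
Remark: the sense of induction assumed in step 3 is that established for 2-substituted acroleins with this catalyst family ((S)-catalyst sends the diene to the C2-Re face). The target needs the C2-Si/C3-Re face of tiglaldehyde, hence the (R)-catalyst; the antipodal catalyst would be used if the adduct proved to be the enantiomer.

**Route**

Step 1
Reactants: 1 2,2-dimethylcyclohexanone
Product: 3 6,6-dimethylcyclohex-1-en-1-yl trifluoromethanesulfonate, via lithium enolate 2 (not isolated)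
Conditions: LDA, THF, −78 °C; PhNTf2, −78 → 0 °C; H2O
Reagents that add atoms: N-phenylbis(trifluoromethanesulfonimide), O=S(=O)(N(c1ccccc1)S(=O)(=O)C(F)(F)F)C(F)(F)F
Why: The ketone has a single enolisable α-position, so deprotonation and O-triflation of the enolate (enol triflate formation) can give only this regioisomer.

Step 2
Reactants: 3 6,6-dimethylcyclohex-1-en-1-yl trifluoromethanesulfonate; 4 tributyl(vinyl)stannane
Product: 5 6,6-dimethyl-1-vinylcyclohex-1-ene
Conditions: Pd(PPh3)4 (cat.), LiCl, THF, 65 °C
Reagents that add atoms: none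
Why: Stille coupling of a cyclohexenyl triflate with a vinylstannane in the presence of LiCl is the standard entry to 1-vinylcyclohexenes and fixes the diene position without any cationic intermediate.

Step 3
Reactants: 5 6,6-dimethyl-1-vinylcyclohex-1-ene; 6 tiglaldehyde
Product: 7 (1R,2S)-1,2,5,5-tetramethyl-1,2,3,5,6,7,8,8a-octahydronaphthalene-1-carbaldehyde (C8a epimers)
Conditions: (R)-o-tolyl-CBS oxazaborolidine (20 mol %), Tf2NH (18 mol %), CH2Cl2, −78 → −20 °C
Reagents that add atoms: none
Why: Lewis-acid-catalysed asymmetric Diels–Alder reaction: the unsubstituted diene terminus bonds to the enal β-carbon so that the formyl-bearing carbon becomes C9 next to C10 (the usual orientation of 1-vinylcyclohexenes with α-substituted enals), the E-geometry of 6 makes the 8- and 9-methyl groups cis, and the cationic oxazaborolidine holds the s-trans enal with one face shielded so that the diene should add to the C2-Si/C3-Re face, setting 8S and 9R.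

Step 4
Reactants: 7 Diels–Alder aldehyde
Product: 8 [(1R,2S)-1,2,5,5-tetramethyl-1,2,3,5,6,7,8,8a-octahydronaphthalen-1-yl]methanol
Conditions: NaBH4, MeOH, 0 °C
Reagents that add atoms: none
Why: Borohydride reduction of a non-enolisable neopentyl aldehyde gives the primary alcohol without touching C8 or C9.

Step 5
Reactants: 8 neopentyl alcohol
Product: 9 (1R,2S)-1-(iodomethyl)-1,2,5,5-tetramethyl-1,2,3,5,6,7,8,8a-octahydronaphthalene
Conditions: I2, PPh3, imidazole, toluene, 90 °C
Reagents that add atoms: iodine, II
Why: Garegg–Samuelsson (Appel-type) iodination, in which iodide displaces the phosphorus-activated oxygen at the primary carbon; the neopentyl position needs heat but no cation is formed, so no skeletal shift is expected.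

Step 6
Reactants: 9 Δ5(6) iodide
Product: 10 (1R,2S)-1-(iodomethyl)-1,2,5,5-tetramethyl-1,2,3,4,5,6,7,8-octahydronaphthalene
Conditions: TsOH·H2O (10 mol %), benzene, 60 °C
Reagents that add atoms: none
Why: Acid-catalysed olefin isomerisation under thermodynamic control: protonation at C6 gives the tertiary C5 cation, which should lose H10 to give the tetrasubstituted C5=C10 olefin, so both C10 epimers converge; it is run on the iodide because a free C11 hydroxyl would trap the C5 cation as a tetrahydrofuran.

Step 7
Reactants: 10 Δ5(10) iodide; 11 dimethyl squarate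
Product: 15 3-(decalinylmethyl)-4-methoxycyclobut-3-ene-1,2-dione, via alkyllithium 12 (not isolated), via lithium alkoxide adduct 13 (not isolated), via trifluoroacetate 14 (not isolated)
Conditions: t-BuLi (2.1 equiv), Et2O–pentane, −78 °C; 11, THF, −78 °C; (CF3CO)2O, −78 °C; H2O, then NaHCO3 wash
Reagents that add atoms: water, O
Why: Iodine–lithium exchange gives a primary alkyllithium without β-hydrogen that adds 1,2 to one carbonyl of the symmetrical squarate; O-trifluoroacetylation and aqueous work-up then ionise the ester, water adds at the methoxy-bearing terminus of the allyl cation and methanol is lost (the standard squarate-to-alkylcyclobutenedione protocol), the cold and brief acid exposure sparing the tetrasubstituted olefin.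

Step 8
Reactants: 16 methyl vinyl ether
Product: 18 (Z)-1-bromo-2-methoxyethene, via dibromo ether 17 (not isolated)
Conditions: Br2, CH2Cl2, −78 °C; i-Pr2NEt, −78 °C → reflux; fractional distillation
Reagents that add atoms: bromine, BrBr
Why: Bromination of the enol ether followed by amine-induced loss of HBr from the α-bromo ether (bromination–dehydrobromination) should give mainly the Z-2-bromovinyl ether, which is purified by distillation.

Step 9
Reactants: 15 3-(decalinylmethyl)-4-methoxycyclobut-3-ene-1,2-dione; 18 (Z)-1-bromo-2-methoxyethene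
Product: 21 2-(decalinylmethyl)-4-hydroxy-3-methoxy-4-[(Z)-2-methoxyvinyl]cyclobut-2-en-1-one (both C4 epimers), via methoxyvinyllithium 19 (not isolated), via lithium alkoxide 20 (not isolated)
Conditions: 18, t-BuLi (2.0 equiv), THF–Et2O, −78 °C; 15, −78 °C; sat. aq. NH4Cl, −78 °C; used crude
Reagents that add atoms: none
Why: Bromine–lithium exchange gives the Z-2-alkoxyvinyllithium, stable at −78 °C because Li and OMe are cis, which adds to the carbonyl next to the methoxy-bearing carbon since the other carbonyl is deactivated as a vinylogous ester (the established regiochemistry for 3-alkoxycyclobutenediones); the carbinol centre forms as both epimers, which is of no consequence, and the neutral quench avoids acid-induced rearrangement of the β-alkoxyvinyl carbinol to an enal.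

Step 10
Reactants: 21 4-hydroxy-4-(methoxyvinyl)cyclobutenone
Product: 24 3-(decalinylmethyl)-2,5-dimethoxybenzene-1,4-diol, via dienylketene 22 (not isolated), via cyclohexadienone 23 (not isolated)
Conditions: degassed toluene, 110 °C, Ar
Reagents that add atoms: none
Why: Heating should cause conrotatory 4π-electrocyclic opening of the cyclobutenone bond between the carbonyl and carbinol carbons (C4′ and C1′), the hydroxyl rotating outward and the methoxyvinyl group inward, to give dienylketene 22. Disrotatory 6π-electrocyclisation then joins the ketene carbon (C4′) to the methoxy-bearing vinyl terminus (C5′), closing the six-membered ring as cyclohexadienone 23, which enolises to the aromatic hydroquinone 24. The closest known reaction is the thermal ring expansion of 4-alkenyl-4-hydroxycyclobutenones to hydroquinones (Moore rearrangement). No stereocentre results: the sp3 carbon of 23 is lost on aromatisation and both carbinol epimers of 21 converge. The step needs outward rotation of the hydroxyl, which the torquoselectivity of donor substituents secures and which closes off the competing furanone pathway. The oxygen pattern is already fixed by the order of the two additions to the squarate, so C11 ends between a hydroxyl-bearing and a methoxy-bearing carbon and the second methoxy sits next to the only ring hydrogen.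

Step 11
Reactants: 24 hydroquinone (used directly)
Product: 25 3-(decalinylmethyl)-2,5-dimethoxy-1,4-benzoquinone
Conditions: Ag2O, Na2SO4, Et2O, 23 °C
Reagents that add atoms: none
Why: Electron-rich hydroquinones are oxidised to p-benzoquinones by silver(I) oxide under neutral conditions that leave the olefin and both vinylogous esters untouched.

Step 12
Reactants: 25 dimethoxyquinone
Product: 27 3-(decalinylmethyl)-2-hydroxy-5-methoxy-1,4-benzoquinone (target), via potassium salt 26 (not isolated)
Conditions: KOH, MeOH–H2O, 23 → 50 °C; cold 1 M HCl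
Reagents that add atoms: potassium hydroxide, [K+].[OH-]
Why: Saponification of a vinylogous ester by addition–elimination of hydroxide at C2′: the methoxy group flanked by the bulky C11 substituent is twisted out of conjugation and is the more ester-like one (a selectivity known for 3-alkyl-2,5-dimethoxybenzoquinones of this type), the resulting vinylogous carboxylate resists a second hydrolysis, and cold, brief acidification avoids cyclisation of the hydroxyquinone onto the C5=C10 olefin.

**Compound list**

1 | 2,2-dimethylcyclohexanone | CC1(C)CCCCC1=O | starting material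
2 | lithium enolate of 1 | CC1(C)CCCC=C1O[Li] | intermediate (not isolated)
3 | 6,6-dimethylcyclohex-1-en-1-yl trifluoromethanesulfonate | CC1(C)CCCC=C1OS(=O)(=O)C(F)(F)F | intermediate
4 | tributyl(vinyl)stannane | C=C[Sn](CCCC)(CCCC)CCCC | starting material
5 | 6,6-dimethyl-1-vinylcyclohex-1-ene | C=CC1=CCCCC1(C)C | intermediate
6 | tiglaldehyde, (E)-2-methylbut-2-enal | C/C=C(\C)C=O | starting material
7 | (1R,2S)-1,2,5,5-tetramethyl-1,2,3,5,6,7,8,8a-octahydronaphthalene-1-carbaldehyde (C8a undefined) | O=C[C@@]1(C)C2CCCC(C)(C)C2=CC[C@@H]1C | intermediate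
8 | [(1R,2S)-1,2,5,5-tetramethyl-1,2,3,5,6,7,8,8a-octahydronaphthalen-1-yl]methanol (C8a undefined) | OC[C@@]1(C)C2CCCC(C)(C)C2=CC[C@@H]1C | intermediate
9 | (1R,2S)-1-(iodomethyl)-1,2,5,5-tetramethyl-1,2,3,5,6,7,8,8a-octahydronaphthalene (C8a undefined) | IC[C@@]1(C)C2CCCC(C)(C)C2=CC[C@@H]1C | intermediate
10 | (1R,2S)-1-(iodomethyl)-1,2,5,5-tetramethyl-1,2,3,4,5,6,7,8-octahydronaphthalene | IC[C@@]1(C)C2=C(CC[C@@H]1C)C(C)(C)CCC2 | intermediate
11 | dimethyl squarate | COC1=C(OC)C(=O)C1=O | starting material
12 | decalinylmethyllithium | [Li]C[C@@]1(C)C2=C(CC[C@@H]1C)C(C)(C)CCC2 | intermediate (not isolated)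
13 | lithium alkoxide of 4-(decalinylmethyl)-4-hydroxy-2,3-dimethoxycyclobut-2-en-1-one | COC1=C(OC)C(O[Li])(C[C@@]2(C)C3=C(CC[C@@H]2C)C(C)(C)CCC3)C1=O | intermediate (not isolated)
14 | 4-(decalinylmethyl)-2,3-dimethoxy-4-(trifluoroacetoxy)cyclobut-2-en-1-one | COC1=C(OC)C(OC(=O)C(F)(F)F)(C[C@@]2(C)C3=C(CC[C@@H]2C)C(C)(C)CCC3)C1=O | intermediate (not isolated)
15 | 3-(decalinylmethyl)-4-methoxycyclobut-3-ene-1,2-dione | COC1=C(C[C@@]2(C)C3=C(CC[C@@H]2C)C(C)(C)CCC3)C(=O)C1=O | intermediate
16 | methyl vinyl ether | COC=C | starting material
17 | 1,2-dibromo-1-methoxyethane | COC(Br)CBr | intermediate (not isolated)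
18 | (Z)-1-bromo-2-methoxyethene | CO/C=C\Br | intermediate
19 | (Z)-2-methoxyvinyllithium | CO/C=C\[Li] | intermediate (not isolated)
20 | lithium alkoxide of 21 | CO/C=C\C1(O[Li])C(OC)=C(C[C@@]2(C)C3=C(CC[C@@H]2C)C(C)(C)CCC3)C1=O | intermediate (not isolated)
21 | 2-(decalinylmethyl)-4-hydroxy-3-methoxy-4-[(Z)-2-methoxyvinyl]cyclobut-2-en-1-one (C4 epimers) | CO/C=C\C1(O)C(OC)=C(C[C@@]2(C)C3=C(CC[C@@H]2C)C(C)(C)CCC3)C1=O | intermediate
22 | (3Z,5Z)-2-(decalinylmethyl)-4-hydroxy-3,6-dimethoxyhexa-1,3,5-trien-1-one (dienylketene) | O=C=C(C[C@@]1(C)C2=C(CC[C@@H]1C)C(C)(C)CCC2)/C(OC)=C(O)\C=C/OC | intermediate (not isolated)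
23 | 2-(decalinylmethyl)-4-hydroxy-3,6-dimethoxycyclohexa-2,4-dien-1-one | COC1C=C(O)C(OC)=C(C[C@@]2(C)C3=C(CC[C@@H]2C)C(C)(C)CCC3)C1=O | intermediate (not isolated)
24 | 3-(decalinylmethyl)-2,5-dimethoxybenzene-1,4-diol | COc1cc(O)c(OC)c(C[C@@]2(C)C3=C(CC[C@@H]2C)C(C)(C)CCC3)c1O | intermediate
25 | 3-(decalinylmethyl)-2,5-dimethoxy-1,4-benzoquinone | COC1=CC(=O)C(OC)=C(C[C@@]2(C)C3=C(CC[C@@H]2C)C(C)(C)CCC3)C1=O | intermediate
26 | potassium salt of 27 | COC1=CC(=O)C([O-])=C(C[C@@]2(C)C3=C(CC[C@@H]2C)C(C)(C)CCC3)C1=O.[K+] | intermediate (not isolated)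
27 | 3-(decalinylmethyl)-2-hydroxy-5-methoxy-1,4-benzoquinone | COC1=CC(=O)C(O)=C(C[C@@]2(C)C3=C(CC[C@@H]2C)C(C)(C)CCC3)C1=O | target

**Step count**

Total: 12 steps. Longest linear sequence: 11 steps (steps 1–7 and 9–12; step 8 is a one-step side branch).

**Steps most likely to fail**

1. Step 3. The trisubstituted enal may turn over too slowly at the temperatures needed for high facial selectivity, or the enantioselectivity may erode with this hindered diene. Fallback, setting out from 5 and 6 and returning at 8: the cycloaddition would be run with an achiral Lewis acid (EtAlCl2, CH2Cl2, −78 → −20 °C), which should give 7 together with the enantiomeric aldehyde F1. NaBH4 reduction then gives 8 together with the enantiomeric alcohol F2. Esterification with (R)-O-methylmandelic acid (EDC, DMAP) gives the mandelate of 8 F3 and the mandelate of the enantiomer F4, which are separated by chromatography or crystallisation. Saponification of F3 (LiOH, THF–MeOH–H2O) returns 8.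

2. Step 6. The equilibration may stall short of the tetrasubstituted olefin, or the C5 cation may live long enough for a 1,2-methyl shift from C4. Fallback, setting out from 9 and returning at 10: a radical Mukaiyama hydration (Co(acac)2 cat., PhSiH3, O2, THF–i-PrOH) places a hydroxyl on C5 without a free cation and gives the tertiary alcohol F5. Dehydration with Burgess reagent (benzene, 50 °C) should favour the more substituted C5=C10 olefin 10; any 9 regenerated is recycled.

3. Step 12. Hydroxide may attack the less hindered C5′ methoxy carbon instead, or hydrolyse both vinylogous esters. Fallback, setting out from 25 and returning at 27: the hydrolysis would be driven to completion (excess NaOH, aq. MeOH–THF, 60 °C) to the dihydroxyquinone F6. The target would then be regenerated by mono-methylation of the less hindered C5′ hydroxyl, the one next to C6′–H, by vinylogous Fischer esterification (MeOH, PPTS cat., 40 °C).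

**Further compounds**

F1 | step 3 | (1S,2R)-1,2,5,5-tetramethyl-1,2,3,5,6,7,8,8a-octahydronaphthalene-1-carbaldehyde (enantiomer of 7) | O=C[C@]1(C)C2CCCC(C)(C)C2=CC[C@H]1C
F2 | step 3 | [(1S,2R)-1,2,5,5-tetramethyl-1,2,3,5,6,7,8,8a-octahydronaphthalen-1-yl]methanol (enantiomer of 8) | OC[C@]1(C)C2CCCC(C)(C)C2=CC[C@H]1C
F3 | step 3 | (R)-2-methoxy-2-phenylacetate of 8 | CO[C@@H](C(=O)OC[C@@]1(C)C2CCCC(C)(C)C2=CC[C@@H]1C)c1ccccc1
F4 | step 3 | (R)-2-methoxy-2-phenylacetate of F2 | CO[C@@H](C(=O)OC[C@]1(C)C2CCCC(C)(C)C2=CC[C@H]1C)c1ccccc1
F5 | step 6 | (7S,8R)-8-(iodomethyl)-4,4,7,8-tetramethyloctahydronaphthalen-4a(2H)-ol (C4a and C8a undefined) | IC[C@@]1(C)C2CCCC(C)(C)C2(O)CC[C@@H]1C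
F6 | step 12 | 3-(decalinylmethyl)-2,5-dihydroxy-1,4-benzoquinone | OC1=CC(=O)C(O)=C(C[C@@]2(C)C3=C(CC[C@@H]2C)C(C)(C)CCC3)C1=O
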